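The earlier runs and the new flask were computed from invented constants, and the scatter is random.

Follow the electrophile. It is the limiting reagent, so I opened a ledger on it.

| flask | electrophile | free base | protonated nucleophile | protic impurity | temperature | remark | time |
|---|---|---|---|---|---|---|---|
| Friday's | 2 mM | 6 mM | 3 mM | 0.20 mM | −5 °C | run made earlier |  |
| Sunday's | 2 mM | 6 mM | 12 mM | 0.20 mM | 10 °C | run made earlier |  |
| Monday's | 2 mM | 9 mM | 6 mM | 0.20 mM | −5 °C | run made earlier |  |
| west | 2.0 mM | 6.00 mM | 6.00 mM | 0.200 mM |  | at 0 °C throughout | 8.0 min |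
| north | 2.0 mM | 6.00 mM | 6.00 mM | 0.200 mM |  | at 20 °C until 50 s, from then on at 0 °C | 4.0 min |

| run | time / min | target / % | electrophile / % |
|---|---|---|---|
| Friday's | 1.00 | 5.8 | 93.8 |
| Friday's | 2.50 | 11.3 | 88.5 |
| Friday's | 3.00 | 11.5 | 86.9 |
| Friday's | 6.00 | 20.0 | 81.2 |
| Friday's | 15.0 | 29.9 | 69.7 |
| Sunday's | 0.500 | 22.1 | 78.0 |
| Sunday's | 1.00 | 34.1 | 65.9 |
| Sunday's | 1.50 | 41.8 | 57.9 |
| Sunday's | 3.00 | 56.4 | 43.7 |
| Sunday's | 6.00 | 71.8 | 28.8 |
| Monday's | 3.00 | 20.5 | 79.2 |
| Monday's | 5.00 | 28.3 | 71.7 |
| Monday's | 8.00 | 36.0 | 63.4 |
| Monday's | 10.0 | 41.0 | 59.0 |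
| Monday's | 15.0 | 48.2 | 52.5 |

(each reading ± 0.5 percentage points)

- a reading or a percentage of target counts all its forms, free or not

* which of the two ends with the higher amount of target, in percent of the electrophile charged ("neither" if they lie within 2 percentage points) (west / north / neither)
* target at the end, in percent of the electrophile charged, west
* target at the end, in percent of the electrophile charged, north

Each reading has two entries, target and electrophile. Friday's last pair sums to 99.6%, Sunday's to 101% and Monday's to 101%, so the books closed within the scatter. The target entry was therefore the one to price, and I priced it in minutes. If north's warm stage counts as F cold minutes per minute, north's clock reads: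

north's cold time = 3.17 min

F at which the clocks tie = (8.0 min − cold time) / 50 s = 5.80

That tie is the break-even factor, the cold minutes that one warm minute must be worth for north to draw level with west.

The runs price F. Friday reached 20.0% at 6.00 min, Monday 20.5% at 3.00 min, and Sunday 22.1% at 0.500 min. I assumed one shared order in [protonated nucleophile] and [free base]:

order read from Friday to Monday = 0.631, which I carried forward as the round figure 0.7

speed-up from warming, Friday to Sunday = 4.55

apparent activation energy = 63.7 kJ mol⁻¹

F = 6.79

north's clock = 8.82 min

These are readings, scatter included, but F stood above break-even, and north's clock passed west's. So I backed north.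

The forecast differed: neither, with 43% for west and 42.5% for north, from 56 kJ/mol and “first order in NH⁺ and roughly zero order in free base”.

North ended at 47.3% and west at 41.1%, so the answer was north.

    electrophile + nucleophile → acid set free + target (k = 21.4 L mol⁻¹ s⁻¹, Ea = 48.0 kJ mol⁻¹)
    nucleophile + acid set free ⇌ protonated nucleophile, settled at all times (K = 2.00 × 10⁶ L mol⁻¹, ΔH = −61.0 kJ mol⁻¹)
    acid set free + free base ⇌ salt of the base, settled at all times (K = 76400 L mol⁻¹, ΔH = −20.0 kJ mol⁻¹)
    2 nucleophile → homo dimer (k = 4.19 L mol⁻¹ s⁻¹, Ea = 52.0 kJ mol⁻¹)
    crystals ⇌ target, rate k5*(cs5 - [target]) while solid is left; crystals form when [target] > cs5 (solubility = 0.0350 mM, k = 0.289 s⁻¹)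
    protic impurity + free base → quenched reagent (k = 852 L mol⁻¹ s⁻¹, Ea = 39.0 kJ mol⁻¹)
    (constants at 20 °C)

North held 41.8% target at 0.833 min, above west's end, so each warm minute had bought at least 9.60 cold ones, past break-even. The main reason for north's amount was the pairing of acid set free with free base to salt of the base: with that pairing taken away, north ended at 3.52% against 47.3%, and the answer on which flask led turned. West's charge run at 25 °C made 91.3% in 8.0 min, more than west's 81.8% after 80.0 min, so each minute there was worth over 10.0 cold ones.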